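(The runs are calculated on assumed constants; the scatter is artificial.)

The product asked about is the same pair of mirror images in theta and epsilon, two flasks charged alike that differ in their time, so you can turn the settings in order and see which one moves its excess.

| flask | left-handed substrate | right-handed substrate | solid reagent | remark | time |
|---|---|---|---|---|---|
| cedar | 26 mM | 26 mM | 2.7 equiv | run made earlier |  |
| ash | 26 mM | 26 mM | 6 equiv | run made earlier |  |
| maple | 13 mM | 13 mM | 4 equiv | run made earlier |  |
| theta | 26 mM | 26 mM | 4.00 equiv |  | 5.0 h |
| epsilon | 26 mM | 26 mM | 4.00 equiv |  | 1.2 h |

- cedar (time / h: left-handed product / %, right-handed product / %): 0.500: 0, 0.8; 0.833: 4.0, 1.8; 1.33: 4.0, 4.0; 2.00: 7.7, 6.5; 4.00: 12.6, 10.9; 6.00: 19.6, 17.3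
- ash (time / h: left-handed product / %, right-handed product / %): 0.500: 1.1, 1.8; 0.833: 0.8, 2.6; 1.33: 5.3, 2.1; 2.00: 6.5, 6.8; 4.00: 12.4, 12.0; 6.00: 16.2, 16.5
- maple (time / h: left-handed product / %, right-handed product / %): 0.500: 1.4, 1.3; 0.833: 2.1, 1.8; 1.50: 6.2, 3.0; 3.00: 11.2, 7.4; 6.00: 19.3, 18.5

(each reading ± 1 percentage point)

- partner is single-handed; left-handed substrate and right-handed substrate are mirror images of each other, charged as a racemate, each of them at the stated concentration
- given per volume of solution although it is solid: solid reagent
- steps thought possible: partner + left-handed substrate -> left-handed product; partner + right-handed substrate -> right-handed product; left-handed substrate <-> right-handed substrate; left-handed product <-> right-handed product; solid reagent <-> partner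
- at the start none of the solid reagent is in solution
- an excess is the difference of the two amounts in percent of their sum
- an excess is below zero if the other one leads
- the handed part of partner does not stay in what it makes, so the products of the two hands are mirror images too

* which of the two ends with the higher excess of left-handed product over right-handed product in the product ("neither" if they lie within 2 percentage points) (theta / epsilon / neither)
* excess of left-handed product over right-handed product in the product at the end, theta
* excess of left-handed product over right-handed product in the product at the end, epsilon

Take solid reagent first: by hand, more of it should give more product if dissolved partner rose with it, but cedar at 2.7 equiv holds 36.9% of product at 6.00 h and ash at 6 equiv holds 32.7%, so the readings show no gain. Halving the substrate should leave the percent unchanged if the rate is first order in substrate, and maple at 13 mM reads 37.8% at 6.00 h.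

That leaves time, where a steady selectivity should hold the excess constant. Yet, averaged over the three runs, the difference between the two products goes from 1.6 percentage points at the readings of 2.00 h to 3.00 h to 0.93 points at 6.00 h, while the averaged product of both hands grows from 15.4% to 35.8%. I read this as a difference that has stopped growing, so the excess should fall as one over time. The late excess is 2.61%, which gives 0.156 h, the excess-time E, the excess multiplied by the time of its reading; each reading behind it scatters by 1 point, so E is rough.

log e = log E − log t

log(t of theta / t of epsilon) = 0.620

So I reckon 3.13% for theta and 13.0% for epsilon, whose time lies before those late readings, which makes its number the weaker.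

The forecast says neither, with 5% (1.5% to 8.5%) for theta and 6% (1.5% to 10.5%) for epsilon, holding that its late and early points “show no significant decay”; my reckoning differs there.

The flask gives epsilon: 2.48% in theta, 12.4% in epsilon.

    partner + left-handed substrate → left-handed product (k = 0.00740 /M/s)
    partner + right-handed substrate → right-handed product (k = 0.00270 /M/s)
    left-handed substrate ⇌ right-handed substrate (k = 5.50 × 10⁻⁴ /s)
    left-handed product ⇌ right-handed product (k = 4.60 × 10⁻⁴ /s)
    solid reagent ⇌ partner, rate k5*(cs5 - [partner]) while solid is left; crystals form when [partner] > cs5 (solubility = 4.40 mM, k = 0.00180 /s)

The relaxation half-life of the two products by their own step, both ways together, is 0.209 h in epsilon, shorter than 5.0 h and than 1.2 h. The selectivity factor of the two partner steps is 2.74, yet theta at 5.00 h holds 14.9% against 14.2%. Excess times time comes to 0.124 h in theta and 0.149 h in epsilon, beside the 0.156 h read from the runs. For the flask like epsilon but with 16.0 equiv of solid reagent, E contains no solid reagent and gives 13.0% again at 1.2 h; the computed answer is 12.4%.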